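Take the charge as your unit, so that the amounts in the runs are fractions of the X charged.

| flask | X | remark | time |
|---|---|---|---|
| south-west | 1.9 M | run made earlier |  |
| flask | 2.8 M |  | 2.0 h |

south-west run (percent of the X charged)

| time / h | Z / % | J / % | X / % |
|---|---|---|---|
| 0.167 | 1 | 13 | 85 |
| 0.500 | 4 | 35 | 60 |
| 0.833 | 0 | 48 | 37 |
| 1.33 | 10 | 51 | 5 |
| 2.00 | 27 | 34 | 0 |
| 2.50 | 41 | 21 | 0 |

(readings scatter by 2 percentage points)

- X is a solid; its amount is given per volume of the solution
- steps that have been proposed: J -> E; E -> L; L -> Q; Q -> Z; X <-> J
- at the start none of X is in solution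
- J means what is dissolved; the solid is not counted in it

- amount of Z at 2.0 h, in percent of the X charged
- concentration of J in solution at 12 min, in percent of saturation
- the change that raises the amount of Z at 2.0 h, in percent of the X charged most ("none" if none brings more than 2 percentage points) (ash / larch / none)
- amount of Z at 2.0 h, in percent of the X charged, after ash

- ash: doubling the dissolution coefficient of X, all else as stated
- larch: doubling the solubility of X, all else as stated

In the south-west run X falls nearly straight, pseudo-zero-order: 60 % at 0.500 h, 37 % at 0.833 h, 5 % at 1.33 h. So I read the feed as a steady molar stream that hardly feels how much solid lies there. Two times then count. Each is a solid life, the time the whole charge needs at that mean feed: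

τ, south-west = 1.40 h

τ, flask = 2.06 h

Their quotient is the life ratio 0.679. I take the steps after the feed to run alike in both flasks. While solid stands, the same molar amount is then a smaller fraction of the larger charge, by this ratio.

By this estimate the flask's solid life just outlasts the 2.0 h asked. The south-west life is shorter, but at 2.00 h that run still holds 39.0 % between J and Z. So I take its Z as made from J dissolved while solid stood:

Z, flask = 0.679 × 27 % = 18.3 %, with 1.4 percentage points from the scatter of that reading

The forecast says 19 %, 9 %, larch and 31 %, on the ground that “the flask follows the same molar J history as the south-west run”. My figure for Z lies slightly lower.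

    J → E (k = 2.33 × 10⁻⁴ s⁻¹)
    E → L (k = 0.00469 s⁻¹)
    L → Q (k = 0.00177 s⁻¹)
    Q → Z (k = 2.55 × 10⁻⁴ s⁻¹)
    X ⇌ J, rate k5*(cs5 - [J]) while solid is left; crystals form when [J] > cs5 (solubility = 2.20 M, k = 2.43 × 10⁻⁴ s⁻¹)

The flask gives 18.2 % of Z. Its J at 12 min stands at 14.8 % of saturation, against the forecast's 9 %. Larch is best at 14 points, over ash at 10 points, and ash gives 28.2 %. At 2.00 h the flask still held 12.9 % as X. For the same flask read at 80 min, the life ratio times the south-west 10 % gives 6.79 %, and that flask holds 6.47 %.

The data are calculated on assumed constants; scatter was added.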